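The quinone ring (C1 carbonyl beside the CH, C2–OH, C3–heneicosyl, C4 carbonyl, C5–OMe, C6–H) is cut at C5–C6 and C1–C2. The four-carbon arc C2–C3–C4–C5 is a squarate-derived cyclobutenedione whose two carbonyl carbons become C2 and C5; the two-carbon arc C6–C1 is a (Z)-2-isopropoxyvinyl anion. In one pot the anion adds to the future C5 carbonyl, the alkoxide is O-methylated, and heating opens the four-membered ring to a dienylketene whose 6π closure joins C1 to C2 (Moore ring expansion). The step exploits the para relation of the OMe- and OH-bearing ring carbons. Cleavage of both isopropyl ethers and autoxidation then give the hydroxyquinone.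

Key step: step 3

Assumption: 1-bromoheneicosane is taken as a catalogue chemical; the target has no stereocentre and is treated as its 2-hydroxy-1,4-quinone tautomer.

Step 1
Reactants: 1 1-bromoheneicosane; 2 diisopropyl squarate (3,4-di(propan-2-yloxy)cyclobut-3-ene-1,2-dione)
Product: 5 3-heneicosyl-4-(propan-2-yloxy)cyclobut-3-ene-1,2-dione, via heneicosylmagnesium bromide 3 (not isolated), via bromomagnesium alkoxide adduct 4 (not isolated)
Conditions: 1, Mg turnings, THF, 50 °C; added to 2, THF, −78 °C; (CF3CO)2O, −78 → 0 °C; aq. NaHCO3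
Reagents that add atoms: none
Why: Grignard 1,2-addition to one squarate carbonyl at −78 °C, followed by anhydride-promoted loss of the tertiary oxygen and hydrolysis of the isopropoxy-stabilised cation on work-up, is the standard conversion of a squarate diester into a 3-alkyl-4-alkoxycyclobutenedione, and no stereocentre survives.

Step 2
Reactants: 6 isopropyl vinyl ether
Product: 8 (Z)-1-bromo-2-(propan-2-yloxy)ethene, via dibromide 7 (not isolated)
Conditions: Br2, pentane, −78 °C; then PhNEt2, 90–100 °C, distillation at reduced pressure
Reagents that add atoms: bromine, BrBr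
Why: Electrophilic bromine addition to the enol ether and amine-induced dehydrobromination of the α-bromo ether should give mainly the Z isomer, which is the favoured geometry of 1-halo-2-alkoxyethenes (cis effect) and the one needed for a stable β-alkoxyvinyllithium.

Step 3
Reactants: 5 3-heneicosyl-4-(propan-2-yloxy)cyclobut-3-ene-1,2-dione; 8 (Z)-1-bromo-2-(propan-2-yloxy)ethene
Product: 14 2-heneicosyl-4-methoxy-3,6-di(propan-2-yloxy)phenol, via vinyllithium 9 (not isolated), via lithium alkoxide 10 (not isolated), via methyl ether 11 (not isolated), via dienylketene 12 (not isolated), via cyclohexadienone 13 (not isolated)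
Conditions: 8, t-BuLi (2 equiv), Et2O/THF, −78 °C; 5, −78 °C; MeOTf, −78 → 0 °C; Et3N; then PhMe, 110 °C (THF distilled off), Ar
Reagents that add atoms: methyl trifluoromethanesulfonate, COS(=O)(=O)C(F)(F)F
Why: Bromine–lithium exchange gives the configurationally stable (Z)-2-isopropoxyvinyllithium (cis O and Li cannot undergo anti β-elimination), which adds 1,2 to the ketone-like carbonyl next to the isopropoxy-bearing carbon and so forms the C5–C6 bond, and MeOTf caps the tertiary alkoxide as the future C5–OMe. On heating, the cyclobutenone undergoes conrotatory 4π ring opening with the methoxy donor rotating outward, so the alkenyl group faces the ketene; disrotatory 6π-electrocyclisation of the dienylketene (ketene carbon onto the alkoxyvinyl terminus, six-membered carbocycle) forms the C1–C2 bond, and enolisation of the cyclohexadienone gives the phenol. The closest known reaction type is the Moore ring expansion of 4-alkenyl-4-alkoxycyclobutenones to hydroquinone monoethers. No stereocentre remains, because the racemic carbinol carbon of the adduct and the CH(OiPr) carbon of the dienone both become aromatic. The step needs carbonyl regioselectivity, secured by vinylogous-ester deactivation of the other carbonyl, and complete O-methylation before heating, so that only the C5 oxygen carries methyl and the ketene oxygen emerges as the free C2–OH. It also needs outward rotation of the methoxy group, which the donor substituent secures.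

Step 4
Reactants: 14 2-heneicosyl-4-methoxy-3,6-di(propan-2-yloxy)phenol
Product: 16 2-hydroxy-3-heneicosyl-5-methoxy-1,4-benzoquinone, via benzenetriol 15 (not isolated)
Conditions: BCl3, CH2Cl2, −78 → 0 °C; MeOH, H2O; then air (O2), EtOAc/pH 7 phosphate buffer, rt
Reagents that add atoms: none
Why: BCl3 cleaves secondary (isopropyl) aryl ethers far faster than methyl ethers (Lewis acid ether dealkylation), and the liberated 1,2,4-triol should autoxidise in air to the 2-hydroxy-1,4-benzoquinone, every quinone tautomer converging on the target because only the C5 oxygen carries a methyl group.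

Compound list
1 | 1-bromoheneicosane | CCCCCCCCCCCCCCCCCCCCCBr | starting material
2 | diisopropyl squarate | CC(C)OC1=C(OC(C)C)C(=O)C1=O | starting material
3 | heneicosylmagnesium bromide | CCCCCCCCCCCCCCCCCCCCC[Mg]Br | intermediate
4 | bromomagnesium alkoxide of 4-heneicosyl-4-hydroxy-2,3-di(propan-2-yloxy)cyclobut-2-en-1-one (racemic) | CCCCCCCCCCCCCCCCCCCCCC1(O[Mg]Br)C(OC(C)C)=C(OC(C)C)C1=O | intermediate
5 | 3-heneicosyl-4-(propan-2-yloxy)cyclobut-3-ene-1,2-dione | CCCCCCCCCCCCCCCCCCCCCC1=C(OC(C)C)C(=O)C1=O | intermediate
6 | isopropyl vinyl ether | C=COC(C)C | starting material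
7 | 1,2-dibromo-1-(propan-2-yloxy)ethane (racemic) | BrCC(Br)OC(C)C | intermediate
8 | (Z)-1-bromo-2-(propan-2-yloxy)ethene | Br/C=C\OC(C)C | intermediate
9 | (Z)-2-(propan-2-yloxy)vinyllithium | [Li]/C=C\OC(C)C | intermediate
10 | lithium alkoxide of 2-heneicosyl-4-hydroxy-3-(propan-2-yloxy)-4-[(Z)-2-(propan-2-yloxy)ethenyl]cyclobut-2-en-1-one (racemic) | CCCCCCCCCCCCCCCCCCCCCC1=C(OC(C)C)C(O[Li])(/C=C\OC(C)C)C1=O | intermediate
11 | 2-heneicosyl-4-methoxy-3-(propan-2-yloxy)-4-[(Z)-2-(propan-2-yloxy)ethenyl]cyclobut-2-en-1-one (racemic) | CCCCCCCCCCCCCCCCCCCCCC1=C(OC(C)C)C(OC)(/C=C\OC(C)C)C1=O | intermediate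
12 | (3Z,5Z)-2-heneicosyl-4-methoxy-3,6-di(propan-2-yloxy)hexa-1,3,5-trien-1-one (dienylketene) | CCCCCCCCCCCCCCCCCCCCCC(=C=O)/C(OC(C)C)=C(OC)\C=C/OC(C)C | intermediate
13 | 2-heneicosyl-4-methoxy-3,6-di(propan-2-yloxy)cyclohexa-2,4-dien-1-one (racemic) | CCCCCCCCCCCCCCCCCCCCCC1=C(OC(C)C)C(OC)=CC(OC(C)C)C1=O | intermediate
14 | 2-heneicosyl-4-methoxy-3,6-di(propan-2-yloxy)phenol | CCCCCCCCCCCCCCCCCCCCCc1c(O)c(OC(C)C)cc(OC)c1OC(C)C | intermediate
15 | 3-heneicosyl-5-methoxybenzene-1,2,4-triol | CCCCCCCCCCCCCCCCCCCCCc1c(O)c(O)cc(OC)c1O | intermediate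
16 | 2-hydroxy-3-heneicosyl-5-methoxy-1,4-benzoquinone | CCCCCCCCCCCCCCCCCCCCCC1=C(O)C(=O)C=C(OC)C1=O | target

Total step count: 4. Longest linear sequence: 3 steps (step 1, step 3, step 4); step 2 is a one-step side branch.

Steps most likely to fail

Step 3. O-Methylation of the hindered tertiary lithium alkoxide may lag, or the alkoxide may ring-open anionically before it is capped. Unmethylated material would then divert on heating and the methyl label on the C5 oxygen would be lost. The fallback sets out from 5 and 8 and comes back at 11. The addition of 9 to 5 is quenched at −78 °C with aqueous NH4Cl, and the racemic carbinol 2-heneicosyl-4-hydroxy-3-(propan-2-yloxy)-4-[(Z)-2-(propan-2-yloxy)ethenyl]cyclobut-2-en-1-one F1 is isolated. It is etherified under neutral Purdie conditions (MeI, Ag2O, CaSO4, MeCN, rt) to 11. Purified 11 is then heated in toluene at 110 °C as a separate operation and should give 14 through 12 and 13.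

Step 4. Chelation-assisted loss of the C5 methyl ether may set in once the neighbouring oxygen is borylated, and the electron-rich triol may over-oxidise during aerial oxidation. The fallback sets out from 14 and comes back at 16, and replaces Lewis-acid dealkylation by oxidative dealkylation. The phenol is masked by acetylation (Ac2O, pyridine, DMAP, rt) as 2-heneicosyl-4-methoxy-3,6-di(propan-2-yloxy)phenyl acetate F2, so that oxidation cannot run through the C2–O/C5–OMe pair. (NH4)2Ce(NO3)6 in MeCN/H2O at 0 °C should then remove the two para-disposed isopropyl groups and give 2-acetoxy-3-heneicosyl-5-methoxy-1,4-benzoquinone F3. Mild hydrolysis of this vinylogous anhydride (aq. NaHCO3, THF, rt) gives 16.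

Step 2. The labile α-bromo ether may decompose or hydrolyse during the hot amine dehydrobromination, and the volatile bromo enol ether may be lost on distillation. The fallback sets out from 6 and comes back at 8, and avoids both the α-bromo ether and the hot step. Bromo-alkoxylation of 6 (N-bromosuccinimide, propan-2-ol, 0 °C) gives the stable bromo acetal 2-bromo-1,1-di(propan-2-yloxy)ethane F4. Acetal-to-enol-ether elimination with Me3SiOTf/iPr2NEt (CH2Cl2, −20 °C → rt) should then give 8 together with (E)-1-bromo-2-(propan-2-yloxy)ethene F5. The mixture can be enriched in 8 by fractional distillation or used as such with extra t-BuLi, since the E-lithio species undergoes anti β-elimination at −78 °C and only 9 survives.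

Further compounds
F1 | step 3 | 2-heneicosyl-4-hydroxy-3-(propan-2-yloxy)-4-[(Z)-2-(propan-2-yloxy)ethenyl]cyclobut-2-en-1-one (racemic) | CCCCCCCCCCCCCCCCCCCCCC1=C(OC(C)C)C(O)(/C=C\OC(C)C)C1=O
F2 | step 4 | 2-heneicosyl-4-methoxy-3,6-di(propan-2-yloxy)phenyl acetate | CCCCCCCCCCCCCCCCCCCCCc1c(OC(C)=O)c(OC(C)C)cc(OC)c1OC(C)C
F3 | step 4 | 2-acetoxy-3-heneicosyl-5-methoxy-1,4-benzoquinone | CCCCCCCCCCCCCCCCCCCCCC1=C(OC(C)=O)C(=O)C=C(OC)C1=O
F4 | step 2 | 2-bromo-1,1-di(propan-2-yloxy)ethane | BrCC(OC(C)C)OC(C)C
F5 | step 2 | (E)-1-bromo-2-(propan-2-yloxy)ethene | Br/C=C/OC(C)C
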